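**Retrosynthetic overview**
1. The aryl ether C–O bond is cut last (Mitsunobu of 7-hydroxy-8-methoxycoumarin with a primary epoxy alcohol); the oxirane comes from Sharpless epoxidation of an E-allylic alcohol whose olefin geometry is bought with geraniol.
2. The γ-lactone is cut at C3–C4 and O1–C5. The enabling feature is that O1–C2(=O)–C3(OH)(CH3) of the oxolan-2-one ring is a lactic acid unit: its α-carbon and carboxylate oxygen are 1,3-related nucleophiles, matched to the vicinal C4/C5 dielectrophile of a terminal 1,2-diol cyclic sulfate.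
3. The (S)-lactic acid centre is relayed to the quaternary C3 through a tert-butyl acetal; the diol carbinol centre (D-proline α-aminoxylation of a C6 aldehyde cut from geraniol) is inverted on ring closure to give C5.
4. Ring order: dioxolanone (temporary), cyclic sulfate (temporary), γ-lactone (key step), oxirane, then attachment of the bought coumarin.

Key step: step 8

Assumption: 7-hydroxy-8-methoxycoumarin (daphnetin 8-methyl ether) is taken as a commercial compound, and the aldehyde oxygen of 6 is taken to be the epoxide oxygen of 5 (water opens the tertiary carbon).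

**Step 1**
Reactants: 1 geraniol; 2 tert-butyl(chloro)diphenylsilane
Product: 3 tert-butyl{[(2E)-3,7-dimethylocta-2,6-dien-1-yl]oxy}diphenylsilane
Conditions: imidazole, DMF, 0 °C to rt
Reagents that add atoms: tert-butyl(chloro)diphenylsilane, CC(C)(C)[Si](Cl)(c1ccccc1)c1ccccc1
Why: Standard silylation of a primary allylic alcohol, giving an ether that should survive peracid, periodic acid, hydride, NaH and a lithium enolate.

**Step 2**
Reactants: 3 geranyl silyl ether; 4 3-chloroperbenzoic acid
Product: 5 tert-butyl{[(2E)-5-(3,3-dimethyloxiran-2-yl)-3-methylpent-2-en-1-yl]oxy}diphenylsilane (racemic at the oxirane carbon)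
Conditions: mCPBA (1.0 equiv), NaHCO3, CH2Cl2, −20 to 0 °C
Reagents that add atoms: 3-chloroperbenzoic acid, OOC(=O)c1cccc(Cl)c1
Why: Prilezhaev epoxidation should select the distal 6,7-olefin because the 2,3-olefin is inductively deactivated by the allylic silyloxy group; the new stereocentre is irrelevant as it is destroyed in step 3.

**Step 3**
Reactants: 5 6,7-epoxide
Product: 6 (4E)-6-[(tert-butyldiphenylsilyl)oxy]-4-methylhex-4-enal
Conditions: H5IO6, THF/Et2O/H2O, 0 °C
Reagents that add atoms: none
Why: Periodic acid hydrolyses the trisubstituted epoxide to the glycol and cleaves it in the same flask (Malaprade-type cleavage), losing acetone and leaving the E-olefin and silyl ether untouched.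

**Step 4**
Reactants: 6 aldehyde; 7 nitrosobenzene
Product: 9 (2S,4E)-2-(anilinooxy)-6-[(tert-butyldiphenylsilyl)oxy]-4-methylhex-4-en-1-ol, via α-anilinooxy aldehyde 8 (not isolated)
Conditions: D-proline (20 mol%), DMSO, rt; then NaBH4, EtOH, 0 °C
Reagents that add atoms: nitrosobenzene, O=Nc1ccccc1
Why: Proline-catalysed α-aminoxylation (enamine catalysis, O-selective nitroso aldol) sets the 2S centre by the hydrogen-bonded enamine transition state of D-proline (L-proline gives 2R), and immediate borohydride reduction prevents racemisation of the α-oxy aldehyde.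

**Step 5**
Reactants: 9 anilinooxy alcohol
Product: 10 (2S,4E)-6-[(tert-butyldiphenylsilyl)oxy]-4-methylhex-4-ene-1,2-diol
Conditions: Zn dust, AcOH/THF, rt
Reagents that add atoms: none
Why: Reductive cleavage of the weak N–O bond by dissolving zinc should free the diol without touching the olefin, the silyl ether or the stereocentre.

**Step 6**
Reactants: 10 (S)-diol; 11 1,1'-sulfonyldiimidazole
Product: 12 (4S)-4-{(2E)-4-[(tert-butyldiphenylsilyl)oxy]-2-methylbut-2-en-1-yl}-1,3,2-dioxathiolane 2,2-dioxide
Conditions: NaH (2.2 equiv), THF, 0 °C; then Im2SO2, −40 °C to rt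
Reagents that add atoms: 1,1'-sulfonyldiimidazole, O=S(=O)(n1ccnc1)n1ccnc1
Why: Double O-sulfonylation of the dialkoxide by a sulfuryl-transfer reagent gives the cyclic sulfate at the S(VI) level directly, so no oxidant comes near the trisubstituted olefin, and the carbinol configuration is untouched.

**Step 7**
Reactants: 13 (S)-lactic acid; 14 pivalaldehyde
Product: 15 (2S,5S)-2-tert-butyl-5-methyl-1,3-dioxolan-4-one (cis)
Conditions: p-TsOH (cat.), H2SO4 (trace), pentane, reflux, Dean–Stark; crystallisation from pentane/Et2O at −78 °C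
Reagents that add atoms: pivalaldehyde, CC(C)(C)C=O
Why: Acid-catalysed acetalisation under thermodynamic control (self-regeneration of stereocentres) favours the cis acetal, in which the new acetal centre (2S) is set by the lactic acid centre, and low-temperature crystallisation removes the minor trans isomer.

**Step 8**
Reactants: 12 cyclic sulfate; 15 dioxolanone; 16 lithium hydroxide
Product: 20 (3R,5R)-5-{(2E)-4-[(tert-butyldiphenylsilyl)oxy]-2-methylbut-2-en-1-yl}-3-hydroxy-3-methyloxolan-2-one, via lithium enolate 17 (not isolated), via lithium alkyl sulfate 18 (not isolated), via dilithium carboxylate sulfate 19 (not isolated)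
Conditions: 15 (1.5 equiv), LDA, THF, −78 °C; 12, THF/DMPU, −78 to −30 °C; LiOH·H2O (2.5 equiv), H2O, 0 to 60 °C; then aq NaHSO4 to pH 3, rt
Reagents that add atoms: lithium hydroxide, [Li+].[OH-]
Why: Proposed new method: a one-pot formal [3+2] C,O-annulation in which enolate 17 opens cyclic sulfate 12 by SN2 attack at its primary carbon (lactone C3–C4 bond), hydroxide then unmasks the dioxolanone of 18 to the α-hydroxy carboxylate 19, and this carboxylate displaces the secondary sulfate monoester intramolecularly (O1–C5 bond) with loss of sulfate. The closest known reaction types are the alkylation of this dioxolanone enolate with reactive electrophiles, the opening of 1,2-cyclic sulfates by carbanions followed by a second intramolecular displacement of the sulfate monoester (malonate to cyclopropane; 1,3-dicarbonyl dianion to 2-alkylidenetetrahydrofuran by C- then O-alkylation), and the inverting lactonisation of γ-sulfonyloxy carboxylates. The only ring closed is the γ-lactone, by 5-exo-tet O-alkylation. The quaternary C3 is controlled by the tert-butyl group of the acetal (attack anti to it, net retention of the lactic acid configuration, giving 3R), and C5 by stereospecific inversion of the 2S carbinol carbon from step 4 (giving 5R, side chain cis to the 3-methyl group and trans to the 3-hydroxyl). The step needs C- over O-alkylation and primary over secondary attack in the first displacement, which the hindered carbon-centred enolate and the unhindered terminal CH2 of 12 should secure, and C–O over S–O cleavage in the second, which is secured by keeping the medium basic until the sulfate is consumed, since sulfate monoesters resist S–O hydrolysis in base. Any loss of the silyl group during the basic heating would only anticipate step 9.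

**Step 9**
Reactants: 20 silyl ether lactone
Product: 21 (3R,5R)-3-hydroxy-5-[(2E)-4-hydroxy-2-methylbut-2-en-1-yl]-3-methyloxolan-2-one
Conditions: TBAF, AcOH (1:1), THF, 0 °C to rt
Reagents that add atoms: none
Why: Fluoride-mediated desilylation buffered with acetic acid should free the allylic alcohol without opening or epimerising the α-hydroxy lactone.

**Step 10**
Reactants: 21 allylic alcohol; 22 tert-butyl hydroperoxide
Product: 23 (3R,5S)-3-hydroxy-5-{[(2R,3R)-3-(hydroxymethyl)-2-methyloxiran-2-yl]methyl}-3-methyloxolan-2-one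
Conditions: Ti(OiPr)4 (cat.), D-(−)-diethyl tartrate (cat.), TBHP, 4 Å MS, CH2Cl2, −20 °C
Reagents that add atoms: tert-butyl hydroperoxide, CC(C)(C)OO
Why: Sharpless asymmetric epoxidation of an E-trisubstituted allylic alcohol, in which the D-(−)-tartrate titanium complex delivers oxygen to the face that gives the (2R,3R)-oxirane (the enantiomeric sense to L-(+)-tartrate on geraniol), with reagent control overriding the remote lactone centres; the C5 descriptor changes to S by priority only.

**Step 11**
Reactants: 23 epoxy alcohol; 24 7-hydroxy-8-methoxycoumarin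
Product: 25 7-{[(2R,3R)-3-{[(2S,4R)-4-hydroxy-4-methyl-5-oxooxolan-2-yl]methyl}-3-methyloxiran-2-yl]methoxy}-8-methoxy-2H-chromen-2-one (target)
Conditions: PPh3, DIAD, THF, 0 °C to rt
Reagents that add atoms: none
Why: Mitsunobu etherification of the acidic coumarin phenol at the primary carbinol carbon, which bears no stereocentre, while the tertiary hydroxyl is inert and the oxirane and lactone should survive the neutral conditions.

**Compound list**
1 | geraniol, (2E)-3,7-dimethylocta-2,6-dien-1-ol | CC(C)=CCC/C(C)=C/CO | starting material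
2 | tert-butyl(chloro)diphenylsilane | CC(C)(C)[Si](Cl)(c1ccccc1)c1ccccc1 | starting material
3 | tert-butyl{[(2E)-3,7-dimethylocta-2,6-dien-1-yl]oxy}diphenylsilane | CC(C)(C)[Si](c1ccccc1)(c1ccccc1)OC/C=C(\C)CCC=C(C)C | intermediate
4 | 3-chloroperbenzoic acid | OOC(=O)c1cccc(Cl)c1 | starting material
5 | tert-butyl{[(2E)-5-(3,3-dimethyloxiran-2-yl)-3-methylpent-2-en-1-yl]oxy}diphenylsilane, racemic | CC(C)(C)[Si](c1ccccc1)(c1ccccc1)OC/C=C(\C)CCC1OC1(C)C | intermediate
6 | (4E)-6-[(tert-butyldiphenylsilyl)oxy]-4-methylhex-4-enal | CC(C)(C)[Si](c1ccccc1)(c1ccccc1)OC/C=C(\C)CCC=O | intermediate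
7 | nitrosobenzene | O=Nc1ccccc1 | starting material
8 | (2S,4E)-2-(anilinooxy)-6-[(tert-butyldiphenylsilyl)oxy]-4-methylhex-4-enal | CC(C)(C)[Si](c1ccccc1)(c1ccccc1)OC/C=C(\C)C[C@H](ONc1ccccc1)C=O | intermediate
9 | (2S,4E)-2-(anilinooxy)-6-[(tert-butyldiphenylsilyl)oxy]-4-methylhex-4-en-1-ol | CC(C)(C)[Si](c1ccccc1)(c1ccccc1)OC/C=C(\C)C[C@H](ONc1ccccc1)CO | intermediate
10 | (2S,4E)-6-[(tert-butyldiphenylsilyl)oxy]-4-methylhex-4-ene-1,2-diol | CC(C)(C)[Si](c1ccccc1)(c1ccccc1)OC/C=C(\C)C[C@H](O)CO | intermediate
11 | 1,1'-sulfonyldiimidazole | O=S(=O)(n1ccnc1)n1ccnc1 | starting material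
12 | (4S)-4-{(2E)-4-[(tert-butyldiphenylsilyl)oxy]-2-methylbut-2-en-1-yl}-1,3,2-dioxathiolane 2,2-dioxide | CC(C)(C)[Si](c1ccccc1)(c1ccccc1)OC/C=C(\C)C[C@H]1COS(=O)(=O)O1 | intermediate
13 | (S)-lactic acid | C[C@H](O)C(=O)O | starting material
14 | pivalaldehyde | CC(C)(C)C=O | starting material
15 | (2S,5S)-2-tert-butyl-5-methyl-1,3-dioxolan-4-one (cis) | C[C@@H]1O[C@H](C(C)(C)C)OC1=O | intermediate
16 | lithium hydroxide | [Li+].[OH-] | starting material
17 | lithium (2S)-2-tert-butyl-5-methyl-1,3-dioxol-4-olate | CC1=C([O-])O[C@@H](C(C)(C)C)O1.[Li+] | intermediate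
18 | lithium (2S,4E)-1-[(2S,4R)-2-tert-butyl-4-methyl-5-oxo-1,3-dioxolan-4-yl]-6-[(tert-butyldiphenylsilyl)oxy]-4-methylhex-4-en-2-yl sulfate | CC(C)(C)[Si](c1ccccc1)(c1ccccc1)OC/C=C(\C)C[C@H](OS(=O)(=O)[O-])C[C@@]1(C)O[C@H](C(C)(C)C)OC1=O.[Li+] | intermediate
19 | dilithium (2R,4S,6E)-8-[(tert-butyldiphenylsilyl)oxy]-2-hydroxy-2,6-dimethyl-4-(sulfonatooxy)oct-6-enoate | CC(C)(C)[Si](c1ccccc1)(c1ccccc1)OC/C=C(\C)C[C@H](OS(=O)(=O)[O-])C[C@@](C)(O)C(=O)[O-].[Li+].[Li+] | intermediate
20 | (3R,5R)-5-{(2E)-4-[(tert-butyldiphenylsilyl)oxy]-2-methylbut-2-en-1-yl}-3-hydroxy-3-methyloxolan-2-one | CC(C)(C)[Si](c1ccccc1)(c1ccccc1)OC/C=C(\C)C[C@@H]1C[C@@](C)(O)C(=O)O1 | intermediate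
21 | (3R,5R)-3-hydroxy-5-[(2E)-4-hydroxy-2-methylbut-2-en-1-yl]-3-methyloxolan-2-one | OC/C=C(\C)C[C@@H]1C[C@@](C)(O)C(=O)O1 | intermediate
22 | tert-butyl hydroperoxide | CC(C)(C)OO | starting material
23 | (3R,5S)-3-hydroxy-5-{[(2R,3R)-3-(hydroxymethyl)-2-methyloxiran-2-yl]methyl}-3-methyloxolan-2-one | OC[C@H]1O[C@]1(C)C[C@@H]1C[C@@](C)(O)C(=O)O1 | intermediate
24 | 7-hydroxy-8-methoxycoumarin | COc1c(O)ccc2ccc(=O)oc12 | starting material
25 | 7-{[(2R,3R)-3-{[(2S,4R)-4-hydroxy-4-methyl-5-oxooxolan-2-yl]methyl}-3-methyloxiran-2-yl]methoxy}-8-methoxy-2H-chromen-2-one | COc1c(OC[C@H]2O[C@]2(C)C[C@@H]2C[C@@](C)(O)C(=O)O2)ccc2ccc(=O)oc12 | target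

**Step count and risks**
Total steps: 11. Longest linear sequence: 10 steps (steps 1–6 and 8–11); step 7 is a one-step side branch.

Steps most likely to fail:

Step 8 (proposed new method). The intramolecular displacement of the secondary sulfate monoester may be slower than elimination or adventitious S–O hydrolysis, which would erode the configuration at C5; the enolate may also decompose before it opens the cyclic sulfate. The fallback uses only known steps and takes C5 by retention instead of inversion. It sets out from aldehyde 6: the aminoxylation–reduction of step 4 is run with L-proline and should give, through the (2R)-anilinooxy aldehyde F1, the (2R)-anilinooxy alcohol F2. Zn/AcOH then gives the (2R)-diol F3, and sulfuryl transfer as in step 6 gives the (4R)-cyclic sulfate F4. Enolate 17 is alkylated with F4 at low temperature to the lithium sulfate monoester F5. This is not heated with base but hydrolysed with catalytic H2SO4 and one equivalent of water in THF (S–O cleavage, retention at carbon) to the γ-hydroxy dioxolanone F6. p-TsOH in CH2Cl2 should then effect translactonisation with loss of pivalaldehyde and retention at the carbinol carbon, and the route is rejoined at 20.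

Step 6. The second sulfonylation may fail to close the ring, leaving acyclic imidazolylsulfonates or oligomers, or NaH may induce elimination. The fallback sets out from diol 10 and goes through the S(IV) level: SOCl2/Et3N in CH2Cl2 at 0 °C should give the cyclic sulfite F7 (both sulfur epimers). This is oxidised with catalytic RuCl3 and NaIO4 in MeCN/H2O at 0 °C and quenched as soon as the sulfite is consumed, so that the inductively deactivated olefin is spared. The route is rejoined at 12.

Step 10. The α-hydroxy lactone may chelate titanium and sequester the catalyst, giving slow turnover and poor facial selectivity. The fallback sets out from allylic alcohol 21 and reverses the last two operations: Mitsunobu etherification with 24 (PPh3, DIAD, THF) should give the allyl aryl ether F8. Its trisubstituted olefin is then epoxidised with the D-fructose-derived ketone and Oxone at buffered pH and 0 °C (Shi epoxidation). The spiro transition-state model predicts the (2R,3R)-oxirane, and the electron-poor coumarin double bond should not react. The route is rejoined at the target 25.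

**Further compounds**
F1 | step 8 | (2R,4E)-2-(anilinooxy)-6-[(tert-butyldiphenylsilyl)oxy]-4-methylhex-4-enal | CC(C)(C)[Si](c1ccccc1)(c1ccccc1)OC/C=C(\C)C[C@@H](ONc1ccccc1)C=O
F2 | step 8 | (2R,4E)-2-(anilinooxy)-6-[(tert-butyldiphenylsilyl)oxy]-4-methylhex-4-en-1-ol | CC(C)(C)[Si](c1ccccc1)(c1ccccc1)OC/C=C(\C)C[C@@H](ONc1ccccc1)CO
F3 | step 8 | (2R,4E)-6-[(tert-butyldiphenylsilyl)oxy]-4-methylhex-4-ene-1,2-diol | CC(C)(C)[Si](c1ccccc1)(c1ccccc1)OC/C=C(\C)C[C@@H](O)CO
F4 | step 8 | (4R)-4-{(2E)-4-[(tert-butyldiphenylsilyl)oxy]-2-methylbut-2-en-1-yl}-1,3,2-dioxathiolane 2,2-dioxide | CC(C)(C)[Si](c1ccccc1)(c1ccccc1)OC/C=C(\C)C[C@@H]1COS(=O)(=O)O1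
F5 | step 8 | lithium (2R,4E)-1-[(2S,4R)-2-tert-butyl-4-methyl-5-oxo-1,3-dioxolan-4-yl]-6-[(tert-butyldiphenylsilyl)oxy]-4-methylhex-4-en-2-yl sulfate | CC(C)(C)[Si](c1ccccc1)(c1ccccc1)OC/C=C(\C)C[C@@H](OS(=O)(=O)[O-])C[C@@]1(C)O[C@H](C(C)(C)C)OC1=O.[Li+]
F6 | step 8 | (2S,5R)-2-tert-butyl-5-{(2R,4E)-6-[(tert-butyldiphenylsilyl)oxy]-2-hydroxy-4-methylhex-4-en-1-yl}-5-methyl-1,3-dioxolan-4-one | CC(C)(C)[Si](c1ccccc1)(c1ccccc1)OC/C=C(\C)C[C@@H](O)C[C@@]1(C)O[C@H](C(C)(C)C)OC1=O
F7 | step 6 | (4S)-4-{(2E)-4-[(tert-butyldiphenylsilyl)oxy]-2-methylbut-2-en-1-yl}-1,3,2-dioxathiolane 2-oxide | CC(C)(C)[Si](c1ccccc1)(c1ccccc1)OC/C=C(\C)C[C@H]1COS(=O)O1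
F8 | step 10 | 7-{[(2E)-4-[(2R,4R)-4-hydroxy-4-methyl-5-oxooxolan-2-yl]-3-methylbut-2-en-1-yl]oxy}-8-methoxy-2H-chromen-2-one | COc1c(OC/C=C(\C)C[C@@H]2C[C@@](C)(O)C(=O)O2)ccc2ccc(=O)oc12
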